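## Structural features

The target, (3R,4S,6S,9R,10S)-4-bromo-10-chloro-5,5,9-trimethyl-1-methylidenespiro[5.5]undecane-3,9-diol, is a spiro[5.5]undecane in which ring A (C1–C6) and ring B (C6–C11) share only the quaternary carbon C6; these locants are used throughout. C6 is bonded in ring A to the gem-dimethyl carbon C5, so two fully substituted carbons are neighbours, and to C1, which carries a 1,1-disubstituted exocyclic alkene. Ring A holds the C3 carbinol and the C4 bromide on adjacent carbons, cis to each other; ring B holds the tertiary C9 carbinol (with its methyl) and the C10 chloride on adjacent carbons, hydroxyl and chlorine again cis. The two pairs are separated by C6, which is stereogenic only because the arms of each ring differ (C7 versus C11, C1 versus C5); relaying configuration across this centre, beside the congestion at C5/C6, is the real difficulty. Fragile groups are the methylidene (it moves into the ring with acid and reacts with electrophiles and hydrogenation catalysts), the neopentyl secondary bromide beside an oxygen, the β-chloro tertiary alcohol, and both carbinols, which can ionise or take part in semipinacol shifts. The key step exploits C10: a single CHCl carbon between the oxygenated C9 and C11 (the CH2 bonded to C6), so it can be inserted with its chlorine between the carbonyl carbon and the only enolisable α-carbon of a spiro cyclopent-2-enone that lacks C10. Because that insertion makes the two arms of ring B constitutionally different, the configuration fixed earlier at C6 decides which arm carries chlorine.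

## Logic of the disconnections

31 is traced to 30 by cutting only the O–Si bond at C3. The bromohydrin oxygen therefore stays masked through every basic and organometallic step; the forward cleavage must neither ionise the C9 alcohol nor move the methylidene.

30 is cut at the C9–CH3 bond to give 29. This removes one stereocentre and leaves a ketone flanked by C10–Cl; the forward addition must avoid enolising the acidic α-chloro ketone and must place methyl trans to chlorine.

29 is traced to 27 by removing four hydrogens (C7=C8 and C10=C11). C10 becomes trigonal, so its configuration can be set afterwards under thermodynamic control; the forward step needs a double 1,4-reduction that spares C–Cl, C–Br and the methylidene.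

27 is cut at C9–C10 and C10–C11 to give 24 and the carbene from 25. Ring B shrinks to a five-membered enol derivative and the chlorinated carbon becomes a one-carbon reagent; the forward step must add to the silyl enol ether and not to the methylidene, and the insertion site follows from 24 being a single regioisomer.

24 is traced to 23 by the O–Si bond of the enol ether, and 23 to 21 by cutting C7=C8 (aldol retron). Ring B opens to two arms on C6. The aldehyde arm demands that C1 no longer be a carbonyl at this stage (a formyl group α to a ketone would be lost), so ring A must be complete before ring B is closed.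

21 is traced through 20 and 19 to 18 by functional-group changes of the arms: ketone from a terminal alkene, aldehyde from a protected primary alcohol. No carbonyl then exists while the hydrazide chemistry of ring A is run; the forward oxidation must choose the monosubstituted alkene over the methylidene.

18 is traced through 15 to 14: the exocyclic alkene comes from an endocyclic C1=C2 alkene with a C1 methyl, through the primary allylic alcohol. The exocyclic position cannot be reached by equilibration, so a reductive 1,3-transposition fixes it by mechanism; the precursor is an ordinary 3-methylcyclohexenyl ether.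

14 is traced through 13 to 12 and then, by way of 11, to 9 by cutting O–Si, the C3–H bond and the C4–Br bond. In the conjugated enone, C4 is the only kinetically enolisable carbon (C2 is vinylic), which solves the regiochemistry. C6 gives little bias at C4 because both of its arms are CH2 groups, so the bromination is expected to give both epimers (11). Since this centre can be epimerised through the enol, 12 is reached by separation with return of the other epimer to the equilibrium; the demand on the forward step is a workable separation. The reduction must deliver hydride opposite the axial C5 methyl.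

9 is cut at C1–CH3 with 1,3-transposition of the carbonyl to give 7. This returns to a vinylogous ester in which the two oxygens of a 1,3-dione are differentiated; the forward addition must reach a hindered carbonyl.

7 is cut at C6–C11 to give 6, and 6 is traced to 4 and 5. The quaternary stereocentre is set once, early, by a catalytic decarboxylative allylation that accepts a fully substituted, hindered enolate; the demand is a regiodefined enol carbonate and ligand control.

4 is cut at C6–C7 to give 2 and 3, and 2 comes from 1. All ring A carbons derive from a symmetric dione, so formation of the enol ether raises no regiochemical question.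

## Other disconnections considered

Alternative 1: The cut is the C6–C7 bond, made together with dearomatisation of ring A. Forward, the phenol A2, 4-{2-[2-(2-iodoethyl)-1,3-dioxolan-2-yl]ethyl}-3-methoxy-5-methylphenol, would be deprotonated and its para carbon would displace the tethered primary iodide (6-exo-tet), giving the spiro dienone A1 with ring B as its C9 ketal.
- In its favour: an orcinol ether is cheap; the quaternary carbon and a six-membered ring B arise in one step with no ring expansion; A1 already has the C1 methyl, the C3 oxygen and a leaving group (methoxy) at C5 for the gem-dimethyl group. In step economy up to the spiro[5.5] core it is better than the chosen plan.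
- Against it: A1 has a mirror plane (the two arms of ring B are identical), so C6 is not yet a stereocentre and no absolute configuration is set. The later chlorination must choose between C8 and C10 with no constitutional difference, which is exactly the choice the carbene insertion removes. O-alkylation can compete, double methyl delivery to C5 beside the spiro centre is hindered, and ring A still needs the same bromohydrin and methylidene work.
- Comparison: the mechanism (intramolecular SN2 of an ambident phenolate) is as well founded as a carbene addition and the early steps are fewer, but control of C6 relative to both stereo-pairs is weaker, so the total length would not be shorter once that is repaired.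

Alternative 2: The cut is C2–C3 of ring A. Forward, the α-bromo aldehyde A4, (2S)-2-bromo-3-methyl-3-[8-(prop-1-en-2-yl)-1,4-dioxaspiro[4.5]decan-8-yl]butanal, would be activated by Me2AlCl and undergo an intramolecular carbonyl-ene reaction: the carbonyl carbon bonds to the isopropenyl CH2 and a methyl hydrogen passes to oxygen, giving the cis-bromohydrin A3.
- In its favour: ring A, the C1 methylidene and the C3 carbinol arise in one step with bromine already at C4, and the alkene is born exocyclic. On this point it is better than the chosen plan, which needs an allylic oxidation and a reductive transposition. Me2AlCl also scavenges HCl, which protects the new alkene.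
- Against it: A4 needs the vicinal quaternary carbons C5 and C6 joined on an open chain; its α-bromo aldehyde stereocentre can epimerise through the enol and would have to come from an asymmetric bromination beside a quaternary carbon; the cis/trans outcome rests on a single chair-like transition state. In A3 ring B is a symmetric ketal, so C6 is again not stereogenic.
- Comparison: equal in the number of rings closed by the key step and superior for the methylidene, but weaker on quaternary-carbon assembly and on the relation between the two rings.

Alternative 3: The cut is C1–C2. Forward, In(NTf2)3 would activate the terminal alkyne of the β-keto ester A6, tert-butyl 5-(8-ethynyl-1,4-dioxaspiro[4.5]decan-8-yl)-5-methyl-3-oxohexanoate, and the enol carbon C2 would add 6-exo-dig to the internal alkyne carbon (Conia-ene), giving the cyclic β-keto ester A5 with the exocyclic alkene.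
- In its favour: the step is catalytic, neutral and atom-economical; the methylidene is again formed regiospecifically (equal to alternative 2 and better than the chosen plan on this point); the ester blocks C2, so C4 could be brominated through the dianion.
- Against it: the alkyne sits on a quaternary carbon beside C5, so the cyclisation is hindered; A6 again needs C5–C6 preassembled in an open chain; removal of the tert-butyl ester and decarboxylation beside the methylidene invite migration of the alkene into conjugation; C3 and C4 remain to be set; the symmetric ring B leaves C6 without configuration.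
- Comparison: it would need more steps after the key step than the chosen plan and has no answer to the chlorine regiochemistry, where the chosen plan is stronger.

Key step: step 16

Assumption: the sense of induction in step 4 is taken to follow that established for 2-alkylcyclohexanone allyl enol carbonates with the same ligand class, so the (S) ligand is written for (6R)-7; the antipodal ligand serves if the sense is reversed.

Assumption: 3 is taken as a purchasable, moisture-sensitive reagent that is distilled before use.

## Route

Step 1
Reactants: 1 5,5-dimethylcyclohexane-1,3-dione (dimedone)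
Product: 2 5,5-dimethyl-3-(2-methylpropoxy)cyclohex-2-en-1-one
Conditions: i-BuOH, TsOH·H2O (cat.), PhH, reflux, Dean–Stark
Reagents that add atoms: 2-methylpropan-1-ol, CC(C)CO
Why: Acid-catalysed enol etherification of the symmetric 1,3-dione with azeotropic removal of water gives a single vinylogous ester, which differentiates the future C1 (carbonyl) from the future C3 (enol ether carbon).

Step 2
Reactants: 2 5,5-dimethyl-3-(2-methylpropoxy)cyclohex-2-en-1-one; 3 4-methoxybenzyl chloromethyl ether
Product: 4 rac-6-{[(4-methoxybenzyl)oxy]methyl}-5,5-dimethyl-3-(2-methylpropoxy)cyclohex-2-en-1-one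
Conditions: LiN(i-Pr)2, THF, −78 °C; then 3, −78 → 0 °C
Reagents that add atoms: 4-methoxybenzyl chloromethyl ether (3), COc1ccc(COCCl)cc1
Why: Kinetic α′-deprotonation of the vinylogous ester (Stork–Danheiser enolate) and C-alkylation by the reactive α-chloro ether form the C6–C7 bond; the new stereocentre is racemic and is made planar again in step 3.

Step 3
Reactants: 4 rac-6-{[(4-methoxybenzyl)oxy]methyl}-5,5-dimethyl-3-(2-methylpropoxy)cyclohex-2-en-1-one; 5 allyl chloroformate
Product: 6 2-{[(4-methoxybenzyl)oxy]methyl}-3,3-dimethyl-5-(2-methylpropoxy)cyclohexa-1,5-dien-1-yl prop-2-en-1-yl carbonate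
Conditions: LiN(i-Pr)2, TMEDA, THF, −78 °C; then 5
Reagents that add atoms: allyl chloroformate (5), C=CCOC(=O)Cl
Why: A second α′-deprotonation gives the fully substituted enolate, which the hard chloroformate acylates on oxygen (enol carbonate formation); the ring fixes the enolate geometry, so one regiodefined enol carbonate results.

Step 4
Reactants: 6 2-{[(4-methoxybenzyl)oxy]methyl}-3,3-dimethyl-5-(2-methylpropoxy)cyclohexa-1,5-dien-1-yl prop-2-en-1-yl carbonate
Product: 7 (6R)-6-{[(4-methoxybenzyl)oxy]methyl}-5,5-dimethyl-3-(2-methylpropoxy)-6-(prop-2-en-1-yl)cyclohex-2-en-1-one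
Conditions: Pd2(dba)3 (2.5 mol %), (S)-4-tert-butyl-2-[2-(diphenylphosphanyl)phenyl]-4,5-dihydrooxazole ((S)-t-BuPHOX, 6 mol %), toluene, 30 °C
Reagents that add atoms: none
Why: Pd-catalysed decarboxylative asymmetric allylic alkylation: oxidative addition of zerovalent palladium and loss of CO2 give a π-allylpalladium enolate that couples at C6 inside the chiral ligand sphere, forming the C6–C11 bond and the quaternary stereocentre. The (S) ligand is expected to deliver allyl to the enolate face that gives 6R, and the racemic origin of 6 is irrelevant because the enolate is planar.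

Step 5
Reactants: 7 (6R)-6-{[(4-methoxybenzyl)oxy]methyl}-5,5-dimethyl-3-(2-methylpropoxy)-6-(prop-2-en-1-yl)cyclohex-2-en-1-one
Product: 9 (4S)-4-{[(4-methoxybenzyl)oxy]methyl}-3,5,5-trimethyl-4-(prop-2-en-1-yl)cyclohex-2-en-1-one, via tertiary allylic alcohol 8 (not isolated)
Conditions: MeLi, CeCl3, THF, −78 → 0 °C; then 1 M HCl, 23 °C
Reagents that add atoms: methyllithium, [Li]C
Why: Stork–Danheiser sequence: the organocerium reagent adds 1,2 to the hindered vinylogous ester carbonyl (C1), and acid hydrolysis of the enol ether with loss of water transposes the carbonyl to C3, giving the enone with the C1 methyl; C6 is not touched.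

Step 6
Reactants: 9 (4S)-4-{[(4-methoxybenzyl)oxy]methyl}-3,5,5-trimethyl-4-(prop-2-en-1-yl)cyclohex-2-en-1-one
Product: 12 (4R,6S)-6-bromo-4-{[(4-methoxybenzyl)oxy]methyl}-3,5,5-trimethyl-4-(prop-2-en-1-yl)cyclohex-2-en-1-one, via trimethylsilyl dienol ether 10 (not isolated), via epimeric bromo enone pair 11 (not isolated)
Conditions: LiN(i-Pr)2, Me3SiCl, THF, −78 °C; crude 10, NBS, NaHCO3, THF, −78 → 0 °C; chromatography; the (6R) component of 11: Et3N (cat.), CH2Cl2, 23 °C, then chromatography again
Reagents that add atoms: N-bromosuccinimide, O=C1CCC(=O)N1Br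
Why: Kinetic α′-enolisation (C2 is vinylic, so C4 of the target is the only site), silyl trapping and electrophilic bromination of the cross-conjugated silyl dienol ether place bromine on C4; both epimers (11) are expected, because the two CH2 arms on C6 bias neither face. The bromine-bearing centre is epimerisable through the enol with Et3N, so 12 is taken out by chromatography and the other epimer is returned to the equilibrating pair until the material is used up. The configuration of C4 relative to C6 is therefore fixed by this separation-and-recycling loop and not by facial selectivity.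

Step 7
Reactants: 12 (4R,6S)-6-bromo-4-{[(4-methoxybenzyl)oxy]methyl}-3,5,5-trimethyl-4-(prop-2-en-1-yl)cyclohex-2-en-1-one
Product: 13 (1R,4R,6S)-6-bromo-4-{[(4-methoxybenzyl)oxy]methyl}-3,5,5-trimethyl-4-(prop-2-en-1-yl)cyclohex-2-en-1-ol
Conditions: i-Bu2AlH, CH2Cl2, −78 °C
Reagents that add atoms: none
Why: 1,2-Reduction of the α′-bromo enone: the bulky aluminium hydride attacks C3 from the face opposite the axial C5 methyl (equatorial attack), giving the axial alcohol cis to the equatorial bromide (3R in target numbering). A cis-bromohydrin cannot close to an epoxide.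

Step 8
Reactants: 13 (1R,4R,6S)-6-bromo-4-{[(4-methoxybenzyl)oxy]methyl}-3,5,5-trimethyl-4-(prop-2-en-1-yl)cyclohex-2-en-1-ol
Product: 14 tert-butyl{[(1R,4R,6S)-6-bromo-4-{[(4-methoxybenzyl)oxy]methyl}-3,5,5-trimethyl-4-(prop-2-en-1-yl)cyclohex-2-en-1-yl]oxy}dimethylsilane
Conditions: t-BuMe2SiOTf, 2,6-lutidine, CH2Cl2, −78 → 0 °C
Reagents that add atoms: tert-butyldimethylsilyl trifluoromethanesulfonate, CC(C)(C)[Si](C)(C)OS(=O)(=O)C(F)(F)F
Why: O-Silylation of the hindered axial alcohol with the reactive silyl triflate; the ether masks the bromohydrin oxygen against the bases, hydrides and organometallics that follow.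

Step 9
Reactants: 14 tert-butyl{[(1R,4R,6S)-6-bromo-4-{[(4-methoxybenzyl)oxy]methyl}-3,5,5-trimethyl-4-(prop-2-en-1-yl)cyclohex-2-en-1-yl]oxy}dimethylsilane
Product: 15 {(3R,4S,6R)-4-bromo-3-[(tert-butyldimethylsilyl)oxy]-6-{[(4-methoxybenzyl)oxy]methyl}-5,5-dimethyl-6-(prop-2-en-1-yl)cyclohex-1-en-1-yl}methanol
Conditions: SeO2 (0.5 equiv), t-BuOOH, CH2Cl2, 23 °C
Reagents that add atoms: tert-butyl hydroperoxide, CC(C)(C)OO
Why: SeO2 allylic oxidation (ene reaction, then [2,3]-sigmatropic shift): the only allylic hydrogens on the disubstituted alkene terminus are those of the C1 methyl, because C6 is quaternary, so the methyl is hydroxylated. The terminal allyl group is a much poorer ene partner.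

Step 10
Reactants: 15 {(3R,4S,6R)-4-bromo-3-[(tert-butyldimethylsilyl)oxy]-6-{[(4-methoxybenzyl)oxy]methyl}-5,5-dimethyl-6-(prop-2-en-1-yl)cyclohex-1-en-1-yl}methanol
Product: 18 tert-butyl{[(1R,2S,4R)-2-bromo-4-{[(4-methoxybenzyl)oxy]methyl}-3,3-dimethyl-5-methylidene-4-(prop-2-en-1-yl)cyclohexyl]oxy}dimethylsilane, via allylic sulfonylhydrazine 16 (not isolated), via allylic diazene 17 (not isolated)
Conditions: 2-nitrobenzenesulfonylhydrazide, PPh3, diethyl azodicarboxylate, N-methylmorpholine, −30 → 23 °C
Reagents that add atoms: none
Why: Myers reductive allylic transposition: Mitsunobu N-alkylation, loss of the sulfinic acid to the monoalkyl diazene, and retro-ene loss of N2 deliver hydrogen to C2 and move the alkene to the exocyclic position regiospecifically. It is run before any carbonyl group is unveiled, because the hydrazide would condense with it.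

Step 11
Reactants: 18 tert-butyl{[(1R,2S,4R)-2-bromo-4-{[(4-methoxybenzyl)oxy]methyl}-3,3-dimethyl-5-methylidene-4-(prop-2-en-1-yl)cyclohexyl]oxy}dimethylsilane
Product: 19 {(1R,3S,4R)-3-bromo-4-[(tert-butyldimethylsilyl)oxy]-2,2-dimethyl-6-methylidene-1-(prop-2-en-1-yl)cyclohexyl}methanol
Conditions: DDQ, CH2Cl2/pH 7 buffer, 0 → 23 °C
Reagents that add atoms: none
Why: Oxidative cleavage of the 4-methoxybenzyl ether by DDQ (hydride abstraction, then hydrolysis of the oxocarbenium ion) frees the C7 hydroxyl without touching the silyl ether, the bromide or the unactivated alkenes.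

Step 12
Reactants: 19 {(1R,3S,4R)-3-bromo-4-[(tert-butyldimethylsilyl)oxy]-2,2-dimethyl-6-methylidene-1-(prop-2-en-1-yl)cyclohexyl}methanol
Product: 20 (1R,3S,4R)-3-bromo-4-[(tert-butyldimethylsilyl)oxy]-2,2-dimethyl-6-methylidene-1-(prop-2-en-1-yl)cyclohexane-1-carbaldehyde
Conditions: Dess–Martin periodinane, NaHCO3, CH2Cl2, 0 → 23 °C
Reagents that add atoms: none
Why: Dess–Martin oxidation of the neopentyl primary alcohol gives a non-enolisable aldehyde under buffered conditions that leave the methylidene in place.

Step 13
Reactants: 20 (1R,3S,4R)-3-bromo-4-[(tert-butyldimethylsilyl)oxy]-2,2-dimethyl-6-methylidene-1-(prop-2-en-1-yl)cyclohexane-1-carbaldehyde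
Product: 21 (1R,3S,4R)-3-bromo-4-[(tert-butyldimethylsilyl)oxy]-2,2-dimethyl-6-methylidene-1-(2-oxopropyl)cyclohexane-1-carbaldehyde
Conditions: PdCl2 (10 mol %), CuCl, O2 (1 atm), DMF/H2O (7:1), 23 °C
Reagents that add atoms: water, O
Why: Tsuji–Wacker oxidation: Markovnikov hydroxypalladation of the monosubstituted alkene, which is much faster than that of the hindered 1,1-disubstituted methylidene, gives the methyl ketone and thus the 1,4-keto aldehyde.

Step 14
Reactants: 21 (1R,3S,4R)-3-bromo-4-[(tert-butyldimethylsilyl)oxy]-2,2-dimethyl-6-methylidene-1-(2-oxopropyl)cyclohexane-1-carbaldehyde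
Product: 23 (5R,8R,9S)-9-bromo-8-[(tert-butyldimethylsilyl)oxy]-10,10-dimethyl-6-methylidenespiro[4.5]dec-1-en-3-one, via β-hydroxy ketone 22 (not isolated)
Conditions: KOH, MeOH, 0 → 23 °C
Reagents that add atoms: none
Why: Intramolecular aldol condensation (5-enolexo addition of the methyl ketone enolate to the non-enolisable aldehyde, then E1cB dehydration) forms C7=C8 and closes the five-membered ring. C1 is no longer a carbonyl, so the formyl group cannot be lost by a retro-Claisen path.

Step 15
Reactants: 23 (5R,8R,9S)-9-bromo-8-[(tert-butyldimethylsilyl)oxy]-10,10-dimethyl-6-methylidenespiro[4.5]dec-1-en-3-one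
Product: 24 tert-butyl{[(5S,8R,9S)-9-bromo-10,10-dimethyl-6-methylidene-3-[(triethylsilyl)oxy]spiro[4.5]deca-1,3-dien-8-yl]oxy}dimethylsilane
Conditions: Et3SiOTf, Et3N, CH2Cl2, 0 °C
Reagents that add atoms: triethylsilyl trifluoromethanesulfonate, CC[Si](CC)(CC)OS(=O)(=O)C(F)(F)F
Why: Soft enolisation: O-silylation and deprotonation at C11, the only enolisable position (C7 is vinylic, C6 quaternary), give one cross-conjugated silyl dienol ether without an amide base beside the bromide. The triethylsilyl group resists alkoxide better than trimethylsilyl, yet is lost readily in the next step.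

Step 16
Reactants: 24 tert-butyl{[(5S,8R,9S)-9-bromo-10,10-dimethyl-6-methylidene-3-[(triethylsilyl)oxy]spiro[4.5]deca-1,3-dien-8-yl]oxy}dimethylsilane; 25 trichloromethane (chloroform)
Product: 27 (3R,4S,6S)-4-bromo-3-[(tert-butyldimethylsilyl)oxy]-10-chloro-5,5-dimethyl-1-methylidenespiro[5.5]undeca-7,10-dien-9-one, via dichlorocyclopropane 26 (not isolated)
Conditions: CHCl3, KOt-Bu, hexane, −30 → 0 °C; cold NH4Cl quench, then 23 °C
Reagents that add atoms: chloroform (25), ClC(Cl)Cl
Why: tert-Butoxide deprotonates chloroform and α-elimination of chloride gives singlet dichlorocarbene, which adds in a concerted [2+1] step to the most electron-rich π bond of 24, the C9=C11 silyl enol ether, forming the C9–C10 and C10–C11 bonds of dichlorocyclopropane 26. The strained bicyclo[3.1.0]hexene then undergoes oxygen-assisted disrotatory cyclopropyl-to-allyl cation opening with loss of the endo chloride, breaking the C9–C11 bond, and chloride removes the triethylsilyl group from the oxocarbenium ion to leave dienone 27. The closest known reaction type is the dihalocarbene ring expansion of cyclic silyl enol ethers to 2-halocycloalk-2-enones. The three-membered ring closes by cycloaddition, and the six-membered ring B arises by electrocyclic enlargement of the five-membered ring, not by an end-to-end cyclisation. No stereocentre is created in 27 (C9 and C11 of 26 become trigonal again) and C6 is untouched. The step needs chemoselectivity for the enol ether over the C1 methylidene and the C7=C8 bond, which rests on the high nucleophilicity of the oxygenated alkene and the neopentyl shielding of the methylidene; it needs insertion on the C11 side, which is secured because C11 is the only enolisable position of 23, so that 24 is a single regioisomer. Quenching cold before warming keeps the new dienone away from base, and fast chloride-induced desilylation limits cationic 1,2-shifts.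

Step 17
Reactants: 27 (3R,4S,6S)-4-bromo-3-[(tert-butyldimethylsilyl)oxy]-10-chloro-5,5-dimethyl-1-methylidenespiro[5.5]undeca-7,10-dien-9-one
Product: 29 (3R,4S,6S,10S)-4-bromo-3-[(tert-butyldimethylsilyl)oxy]-10-chloro-5,5-dimethyl-1-methylidenespiro[5.5]undecan-9-one, via chloro enone 28 (not isolated)
Conditions: [(Ph3P)CuH]6, H2O, THF, 23 °C; then Et3N (cat.), CH2Cl2, 23 °C
Reagents that add atoms: none
Why: Stryker-type conjugate reduction: copper hydride adds to the β-carbons C7 and C11 of both enone arms (the order is immaterial), water protonating each copper enolate at once so that the α-chloro enolate has no lifetime; isolated alkenes and carbon–halogen bonds are tolerated. C10 is set under thermodynamic control by enolisation with Et3N: chlorine equatorial in the ring B chair that puts the trigonal C1 axial and the bulky C5 equatorial, that is trans to C1 (10S).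

Step 18
Reactants: 29 (3R,4S,6S,10S)-4-bromo-3-[(tert-butyldimethylsilyl)oxy]-10-chloro-5,5-dimethyl-1-methylidenespiro[5.5]undecan-9-one
Product: 30 (3R,4S,6S,9R,10S)-4-bromo-3-[(tert-butyldimethylsilyl)oxy]-10-chloro-5,5,9-trimethyl-1-methylidenespiro[5.5]undecan-9-ol
Conditions: MeMgBr, CeCl3, THF, −78 °C
Reagents that add atoms: methylmagnesium bromide, C[Mg]Br
Why: 1,2-Addition of the weakly basic organocerium reagent avoids enolisation or displacement at the α-chloro ketone. Methyl enters along the equatorial trajectory on the face away from the neighbouring equatorial chlorine, so methyl is trans and the axial hydroxyl cis to chlorine (9R); an axial alkoxide beside an equatorial chloride cannot close to an epoxide.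

Step 19
Reactants: 30 (3R,4S,6S,9R,10S)-4-bromo-3-[(tert-butyldimethylsilyl)oxy]-10-chloro-5,5,9-trimethyl-1-methylidenespiro[5.5]undecan-9-ol
Product: 31 (3R,4S,6S,9R,10S)-4-bromo-10-chloro-5,5,9-trimethyl-1-methylidenespiro[5.5]undecane-3,9-diol
Conditions: HF·pyridine, pyridine, THF, 0 → 23 °C
Reagents that add atoms: none
Why: Fluoride-mediated cleavage of the Si–O bond; buffered HF·pyridine is not basic enough to trigger semipinacol or epoxide chemistry of the two cis-halohydrins, and not acidic enough to isomerise the methylidene or ionise the tertiary alcohol.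

## Compound list

1 | 5,5-dimethylcyclohexane-1,3-dione (dimedone) | CC1(C)CC(=O)CC(=O)C1 | starting material
2 | 5,5-dimethyl-3-(2-methylpropoxy)cyclohex-2-en-1-one | CC(C)COC1=CC(=O)CC(C)(C)C1 | intermediate
3 | 1-[(chloromethoxy)methyl]-4-methoxybenzene (4-methoxybenzyl chloromethyl ether) | COc1ccc(COCCl)cc1 | starting material
4 | rac-6-{[(4-methoxybenzyl)oxy]methyl}-5,5-dimethyl-3-(2-methylpropoxy)cyclohex-2-en-1-one | O=C1C=C(OCC(C)C)CC(C)(C)C1COCc2ccc(OC)cc2 | intermediate
5 | prop-2-en-1-yl carbonochloridate (allyl chloroformate) | C=CCOC(=O)Cl | starting material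
6 | 2-{[(4-methoxybenzyl)oxy]methyl}-3,3-dimethyl-5-(2-methylpropoxy)cyclohexa-1,5-dien-1-yl prop-2-en-1-yl carbonate | C=CCOC(=O)OC1=C(COCc2ccc(OC)cc2)C(C)(C)CC(OCC(C)C)=C1 | intermediate
7 | (6R)-6-{[(4-methoxybenzyl)oxy]methyl}-5,5-dimethyl-3-(2-methylpropoxy)-6-(prop-2-en-1-yl)cyclohex-2-en-1-one | O=C1C=C(OCC(C)C)CC(C)(C)[C@]1(CC=C)COCc2ccc(OC)cc2 | intermediate
8 | (6R)-6-{[(4-methoxybenzyl)oxy]methyl}-1,5,5-trimethyl-3-(2-methylpropoxy)-6-(prop-2-en-1-yl)cyclohex-2-en-1-ol (both C1 epimers) | CC1(O)C=C(OCC(C)C)CC(C)(C)[C@]1(CC=C)COCc2ccc(OC)cc2 | intermediate (not isolated)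
9 | (4S)-4-{[(4-methoxybenzyl)oxy]methyl}-3,5,5-trimethyl-4-(prop-2-en-1-yl)cyclohex-2-en-1-one | CC1=CC(=O)CC(C)(C)[C@]1(CC=C)COCc2ccc(OC)cc2 | intermediate
10 | {[(4R)-4-{[(4-methoxybenzyl)oxy]methyl}-3,3,5-trimethyl-4-(prop-2-en-1-yl)cyclohexa-1,5-dien-1-yl]oxy}trimethylsilane | CC1=CC(O[Si](C)(C)C)=CC(C)(C)[C@]1(CC=C)COCc2ccc(OC)cc2 | intermediate (not isolated)
11 | (4R)-6-bromo-4-{[(4-methoxybenzyl)oxy]methyl}-3,5,5-trimethyl-4-(prop-2-en-1-yl)cyclohex-2-en-1-one, both epimers at the bromine-bearing carbon (C4 in target numbering) | CC1=CC(=O)C(Br)C(C)(C)[C@]1(CC=C)COCc2ccc(OC)cc2 | intermediate (not isolated)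
12 | (4R,6S)-6-bromo-4-{[(4-methoxybenzyl)oxy]methyl}-3,5,5-trimethyl-4-(prop-2-en-1-yl)cyclohex-2-en-1-one | CC1=CC(=O)[C@@H](Br)C(C)(C)[C@]1(CC=C)COCc2ccc(OC)cc2 | intermediate
13 | (1R,4R,6S)-6-bromo-4-{[(4-methoxybenzyl)oxy]methyl}-3,5,5-trimethyl-4-(prop-2-en-1-yl)cyclohex-2-en-1-ol | CC1=C[C@@H](O)[C@@H](Br)C(C)(C)[C@]1(CC=C)COCc2ccc(OC)cc2 | intermediate
14 | tert-butyl{[(1R,4R,6S)-6-bromo-4-{[(4-methoxybenzyl)oxy]methyl}-3,5,5-trimethyl-4-(prop-2-en-1-yl)cyclohex-2-en-1-yl]oxy}dimethylsilane | CC1=C[C@@H](O[Si](C)(C)C(C)(C)C)[C@@H](Br)C(C)(C)[C@]1(CC=C)COCc2ccc(OC)cc2 | intermediate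
15 | {(3R,4S,6R)-4-bromo-3-[(tert-butyldimethylsilyl)oxy]-6-{[(4-methoxybenzyl)oxy]methyl}-5,5-dimethyl-6-(prop-2-en-1-yl)cyclohex-1-en-1-yl}methanol | OCC1=C[C@@H](O[Si](C)(C)C(C)(C)C)[C@@H](Br)C(C)(C)[C@]1(CC=C)COCc2ccc(OC)cc2 | intermediate
16 | N-alkyl-2-nitrobenzenesulfonohydrazide of 15 (the CH2OH of 15 replaced by CH2–N(NH2)–SO2Ar) | NN(CC1=C[C@@H](O[Si](C)(C)C(C)(C)C)[C@@H](Br)C(C)(C)[C@]1(CC=C)COCc2ccc(OC)cc2)S(=O)(=O)c3ccccc3[N+](=O)[O-] | intermediate (not isolated)
17 | monoalkyl diazene of 15 (the CH2OH of 15 replaced by CH2–N=NH) | N=NCC1=C[C@@H](O[Si](C)(C)C(C)(C)C)[C@@H](Br)C(C)(C)[C@]1(CC=C)COCc2ccc(OC)cc2 | intermediate (not isolated)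
18 | tert-butyl{[(1R,2S,4R)-2-bromo-4-{[(4-methoxybenzyl)oxy]methyl}-3,3-dimethyl-5-methylidene-4-(prop-2-en-1-yl)cyclohexyl]oxy}dimethylsilane | C=C1C[C@@H](O[Si](C)(C)C(C)(C)C)[C@@H](Br)C(C)(C)[C@]1(CC=C)COCc2ccc(OC)cc2 | intermediate
19 | {(1R,3S,4R)-3-bromo-4-[(tert-butyldimethylsilyl)oxy]-2,2-dimethyl-6-methylidene-1-(prop-2-en-1-yl)cyclohexyl}methanol | C=C1C[C@@H](O[Si](C)(C)C(C)(C)C)[C@@H](Br)C(C)(C)[C@]1(CC=C)CO | intermediate
20 | (1R,3S,4R)-3-bromo-4-[(tert-butyldimethylsilyl)oxy]-2,2-dimethyl-6-methylidene-1-(prop-2-en-1-yl)cyclohexane-1-carbaldehyde | C=C1C[C@@H](O[Si](C)(C)C(C)(C)C)[C@@H](Br)C(C)(C)[C@]1(CC=C)C=O | intermediate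
21 | (1R,3S,4R)-3-bromo-4-[(tert-butyldimethylsilyl)oxy]-2,2-dimethyl-6-methylidene-1-(2-oxopropyl)cyclohexane-1-carbaldehyde | C=C1C[C@@H](O[Si](C)(C)C(C)(C)C)[C@@H](Br)C(C)(C)[C@]1(CC(C)=O)C=O | intermediate
22 | (5R,8R,9S)-9-bromo-8-[(tert-butyldimethylsilyl)oxy]-1-hydroxy-10,10-dimethyl-6-methylidenespiro[4.5]decan-3-one (both carbinol epimers) | C=C1C[C@@H](O[Si](C)(C)C(C)(C)C)[C@@H](Br)C(C)(C)[C@]12C(O)CC(=O)C2 | intermediate (not isolated)
23 | (5R,8R,9S)-9-bromo-8-[(tert-butyldimethylsilyl)oxy]-10,10-dimethyl-6-methylidenespiro[4.5]dec-1-en-3-one | C=C1C[C@@H](O[Si](C)(C)C(C)(C)C)[C@@H](Br)C(C)(C)[C@]12C=CC(=O)C2 | intermediate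
24 | tert-butyl{[(5S,8R,9S)-9-bromo-10,10-dimethyl-6-methylidene-3-[(triethylsilyl)oxy]spiro[4.5]deca-1,3-dien-8-yl]oxy}dimethylsilane | C=C1C[C@@H](O[Si](C)(C)C(C)(C)C)[C@@H](Br)C(C)(C)[C@]12C=CC(O[Si](CC)(CC)CC)=C2 | intermediate (precursor of the key step)
25 | trichloromethane (chloroform) | ClC(Cl)Cl | starting material
26 | dichlorocarbene adduct of 24: 6,6-dichloro-1-[(triethylsilyl)oxy]bicyclo[3.1.0]hex-2-ene spiro-fused at its C4 to ring A (C9, C10 and C11 form the three-membered ring; both cyclopropane diastereomers) | C=C1C[C@@H](O[Si](C)(C)C(C)(C)C)[C@@H](Br)C(C)(C)[C@]12C=CC3(O[Si](CC)(CC)CC)C2C3(Cl)Cl | intermediate (not isolated)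
27 | (3R,4S,6S)-4-bromo-3-[(tert-butyldimethylsilyl)oxy]-10-chloro-5,5-dimethyl-1-methylidenespiro[5.5]undeca-7,10-dien-9-one | C=C1C[C@@H](O[Si](C)(C)C(C)(C)C)[C@@H](Br)C(C)(C)[C@]12C=CC(=O)C(Cl)=C2 | intermediate (product of the key step)
28 | (3R,4S,6R)-4-bromo-3-[(tert-butyldimethylsilyl)oxy]-10-chloro-5,5-dimethyl-1-methylidenespiro[5.5]undec-7-en-9-one (both C10 epimers) | C=C1C[C@@H](O[Si](C)(C)C(C)(C)C)[C@@H](Br)C(C)(C)[C@]12C=CC(=O)C(Cl)C2 | intermediate (not isolated)
29 | (3R,4S,6S,10S)-4-bromo-3-[(tert-butyldimethylsilyl)oxy]-10-chloro-5,5-dimethyl-1-methylidenespiro[5.5]undecan-9-one | C=C1C[C@@H](O[Si](C)(C)C(C)(C)C)[C@@H](Br)C(C)(C)[C@]12CCC(=O)[C@@H](Cl)C2 | intermediate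
30 | (3R,4S,6S,9R,10S)-4-bromo-3-[(tert-butyldimethylsilyl)oxy]-10-chloro-5,5,9-trimethyl-1-methylidenespiro[5.5]undecan-9-ol | C=C1C[C@@H](O[Si](C)(C)C(C)(C)C)[C@@H](Br)C(C)(C)[C@]12CC[C@@](C)(O)[C@@H](Cl)C2 | intermediate
31 | (3R,4S,6S,9R,10S)-4-bromo-10-chloro-5,5,9-trimethyl-1-methylidenespiro[5.5]undecane-3,9-diol | C=C1C[C@@H](O)[C@@H](Br)C(C)(C)[C@]12CC[C@@](C)(O)[C@@H](Cl)C2 | target

## Step count and least certain steps

Total step count: 19. Longest linear sequence: 19 steps, from 1 to 31; 3, 5 and 25 are bought.

Step 16 (key step). Most likely to go wrong: cleavage of the silyl dienol ether by tert-butoxide back to 23, or attack of trichloromethyl anion or alkoxide on the electrophilic dienone once it has formed. Less likely are cyclopropanation of the methylidene and a cationic 1,2-shift during ring opening (dienone–phenol type), because the cation is a 4,4-disubstituted cyclohexadienyl cation. The fallback separates carbon insertion from chlorination; it sets out from 23 and comes back at 28. Homologation of 23 with trimethylsilyldiazomethane and Me3Al at −78 °C (Lewis-acid-promoted diazoalkane ring expansion, the saturated C11 expected to migrate in preference to the alkenyl C8) would give the α-silyl ketone F1, which is protodesilylated on work-up to the spiro cyclohex-2-enone F2. Kinetic deprotonation of F2 at C10 (again the only enolisable position) and trapping with Me3SiCl would give the dienol ether F3, and N-chlorosuccinimide would then give 28, which step 17 reduces and equilibrates to 29.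

Step 6. Most likely to go wrong: absence of facial discrimination at C4, since the two arms on C6 are both CH2 groups, so that each pass delivers only part of the material as 12. Incomplete chromatographic resolution of the two epimers or slow re-equilibration of the hindered α-proton would then make the recycling loop long. The fallback replaces separation by reagent control; it sets out from the epimer pair 11, used without separation, and comes back at 13. A Corey–Bakshi–Shibata reduction (1-methyl-3,3-diphenyltetrahydro-1H,3H-pyrrolo[1,2-c][1,3,2]oxazaborole as catalyst, catecholborane, toluene, −78 °C) should reduce the (6S) epimer of 11 to 13 faster than the (6R) epimer, for which catalyst and substrate preferences oppose each other. The catalyst enantiomer is the one matched to the (6S) epimer, expected to be (S) if the bromine-bearing α′-carbon acts as the larger carbonyl substituent. Recovered ketone is re-equilibrated with Et3N and resubmitted. This fallback makes no new compound (F0).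

Step 9. Most likely to go wrong: slow or unselective allylic oxidation at the hindered methyl, with over-oxidation to the enal or attack on the allyl side chain. The fallback sets out from 14 and comes back at 18, so it also replaces step 10. A Schenck ene reaction with singlet oxygen (O2, tetraphenylporphyrin, visible light) should abstract a methyl hydrogen, because the C3 hydrogen geminal to the silyloxy group is unreactive, and give the exocyclic alkene with a hydroperoxide at C2, the hydroperoxide F4. PPh3 reduces it to the allylic alcohol F5, and methyl chloroformate with pyridine gives the carbonate F6. Pd2(dba)3 and PBu3 with HCO2H–Et3N then remove the allylic oxygen by hydride delivery to the more substituted terminus of the π-allyl complex (Tsuji formate reduction), which keeps the alkene exocyclic and gives 18.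

Step 17. Most likely to go wrong: loss of chlorine from the α-chloro copper enolate, or 1,2-reduction of the ketone by excess hydride. The fallback sets out from 27 and comes back at 29; it uses two separate boron-hydride conjugate reductions with an isolated intermediate. K[(s-Bu)3BH] (one equivalent, THF, −78 °C) reduces one enone arm to a boron enolate that holds the α-chlorine, and a phenol quench gives the chloro enone 28, which is isolated. A second equivalent saturates C7=C8, and Et3N equilibration then gives 29. This fallback makes no new compound (F0).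

## Further compounds

F1 | step 16 | 10-(trimethylsilyl) ketone from ring expansion of 23: (3R,4S)-4-bromo-3-[(tert-butyldimethylsilyl)oxy]-5,5-dimethyl-1-methylidene-10-(trimethylsilyl)spiro[5.5]undec-7-en-9-one, configuration at C6 as drawn, both C10 epimers | C=C1C[C@@H](O[Si](C)(C)C(C)(C)C)[C@@H](Br)C(C)(C)[C@]12C=CC(=O)C([Si](C)(C)C)C2
F2 | step 16 | (3R,4S,6R)-4-bromo-3-[(tert-butyldimethylsilyl)oxy]-5,5-dimethyl-1-methylidenespiro[5.5]undec-7-en-9-one | C=C1C[C@@H](O[Si](C)(C)C(C)(C)C)[C@@H](Br)C(C)(C)[C@]12C=CC(=O)CC2
F3 | step 16 | trimethylsilyl dienol ether of F2 (C9–OSiMe3, double bonds C7=C8 and C9=C10) | C=C1C[C@@H](O[Si](C)(C)C(C)(C)C)[C@@H](Br)C(C)(C)[C@]12C=CC(O[Si](C)(C)C)=CC2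
F0 | step 6 | none | none
F4 | step 9 | C2 hydroperoxide with exocyclic C1 alkene, from 14 (both C2 epimers) | C=C1C(OO)[C@@H](O[Si](C)(C)C(C)(C)C)[C@@H](Br)C(C)(C)[C@]1(CC=C)COCc2ccc(OC)cc2
F5 | step 9 | C2 allylic alcohol with exocyclic C1 alkene (both C2 epimers) | C=C1C(O)[C@@H](O[Si](C)(C)C(C)(C)C)[C@@H](Br)C(C)(C)[C@]1(CC=C)COCc2ccc(OC)cc2
F6 | step 9 | methyl carbonate of F5 | C=C1C(OC(=O)OC)[C@@H](O[Si](C)(C)C(C)(C)C)[C@@H](Br)C(C)(C)[C@]1(CC=C)COCc2ccc(OC)cc2
F0 | step 17 | none | none
A1 | alternative 1 | spiro 3-methoxy-5-methylcyclohexa-2,5-dien-1-one, spiro-fused at C4 to ring B carrying its C9 ethylene ketal | O=C1C=C(OC)C2(CCC3(OCCO3)CC2)C(C)=C1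
A2 | alternative 1 | 4-{2-[2-(2-iodoethyl)-1,3-dioxolan-2-yl]ethyl}-3-methoxy-5-methylphenol | Oc1cc(OC)c(CCC2(CCI)OCCO2)c(C)c1
A3 | alternative 2 | ring A cis-bromohydrin (3R,4S) with C1 methylidene, ring B as its C9 ethylene ketal | C=C1C[C@@H](O)[C@@H](Br)C(C)(C)C12CCC3(OCCO3)CC2
A4 | alternative 2 | (2S)-2-bromo-3-methyl-3-[8-(prop-1-en-2-yl)-1,4-dioxaspiro[4.5]decan-8-yl]butanal | CC(=C)C1(CCC2(OCCO2)CC1)C(C)(C)[C@H](Br)C=O
A5 | alternative 3 | tert-butyl β-keto ester of ring A in its enol form (ester on C2, enol oxygen on C3, C1 methylidene), ring B as its C9 ethylene ketal | C=C1C(C(=O)OC(C)(C)C)=C(O)CC(C)(C)C12CCC3(OCCO3)CC2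
A6 | alternative 3 | tert-butyl 5-(8-ethynyl-1,4-dioxaspiro[4.5]decan-8-yl)-5-methyl-3-oxohexanoate | C#CC1(CCC2(OCCO2)CC1)C(C)(C)CC(=O)CC(=O)OC(C)(C)C
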